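Slowness was what I had to divide up before the next run. I took it that X becomes J on Z in this flask, with G that must first cross into solution.

in all of them: G 200 mM (held)

| flask | X | Z | remark | time |
|---|---|---|---|---|
| Friday's | 3 M | 4 mM | run made earlier |  |
| Tuesday's | 3 M | 16 mM | run made earlier |  |
| flask | 3.0 M | 8.1 mM |  | 8.0 min |

| run | time / min | J / % |
|---|---|---|
| Friday's | 0.333 | 1.2 |
| Friday's | 1.00 | 5.4 |
| Friday's | 2.00 | 8.7 |
| Friday's | 3.00 | 14.6 |
| Friday's | 4.00 | 17.4 |
| Friday's | 5.00 | 19.5 |
| Friday's | 6.00 | 23.4 |
| Tuesday's | 0.333 | 2.7 |
| Tuesday's | 1.00 | 6.1 |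
| Tuesday's | 2.00 | 14.9 |
| Tuesday's | 3.00 | 21.4 |
| Tuesday's | 4.00 | 27.7 |
| Tuesday's | 5.00 | 33.8 |
| Tuesday's | 6.00 | 37.2 |

(scatter of a reading: 1 percentage point)

- at the start none of G is in solution

- amount of J at 8.0 min, in percent of the X charged
- the change that raises the amount of J at 8.0 min, in percent of the X charged most ("none" if none brings more than 2 percentage points) (dawn / autumn / noon / none)
- amount of J at 8.0 min, in percent of the X charged, after dawn

- dawn: doubling the transfer coefficient of G, all else as stated
- autumn: doubling the amount of Z, all else as stated
- noon: doubling the saturation concentration of G, all else as stated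

I counted slowness as the minutes the whole charge of X would take at a run's average pace. The last readings gave 25.6 min for Friday's run and 16.1 min for Tuesday's, both readings with their scatter. I treated slowness as two waits in series. One ignores Z, and the other shrinks in inverse proportion to [Z]. Solving the two runs gave 13.0 min for the first, which I took for the crossing of G. At [Z] of 8.1 mM the second came to 6.26 min. That made 19.2 min, the flask's slowness, so 8.0 min at that pace gave me 41.6 % of J. In my reckoning the crossing wait was longer than the Z wait.

That pointed my next run away from Z. Autumn gave me 49.7 %. Dawn gave me 62.8 %. Noon, if the pace follows dissolved G in both waits, gave me 83.2 %, more than either. So I chose noon.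

The forecast gave 42 %, chose noon, and put dawn at 57 %, below my 62.8 %. It noted that “the order in G is assumed, since G never varied”.

The flask gave 38.7 %. Noon was best, adding 22 percentage points, and dawn reached 51.1 %.

    G ⇌ D, rate k1*(csat - [D]) (kL = 0.0260 s⁻¹)
    X + D + Z → Z + J (k = 3.20 M⁻² s⁻¹)
    J ⇌ L (K = 1.20, k = 0.00190 s⁻¹)

At 8.00 min, J in the flask was made 2.01 times faster than it was used up, each step taken net, with L at 15.6 %. Counted by the J it held, the flask's slowness came to 20.7 min, against my 19.2 min. For the neighbour with [Z] of 0.0032 M, my two waits gave a slowness of 28.8 min, or 27.8 % of J, and that flask gave 27.5 %.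

The data are simulated for substances that don't exist, noise included.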